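The data come from a simulation for substances that don't exist; noise was put on by code.

The leftover is where I start: the share of the Z charged that does not stand as Q. Pooling the two earlier runs, it is 21.1% at 8.00 h and 12.6% at 30.0 h, though Z itself reads only 1.15% at 8.00 h. So a store other than Z still feeds Q. Pooling seems fair: E differs between the runs, but their last readings differ by 0.2 percentage points, less than the scatter.

| setting | Monday's | Wednesday's | flask |
|---|---|---|---|
| Z | 0.050 M | 0.050 M | 0.050 M |
| X | 2.5 equiv | 2.5 equiv | 2.50 equiv |
| E | 1.2 mM | 1.9 mM | 2.50 mM |
| remark | run made earlier | run made earlier |  |
| time |  |  | 2.0 d |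
| volume of the second phase over the first |  |  | 2.0 |

| run | time / h | Q / % | Z / % |
|---|---|---|---|
| Monday's | 8.00 | 79.6 | 1.9 |
| Monday's | 15.0 | 84.0 | 0 |
| Monday's | 20.0 | 85.9 | 0.3 |
| Monday's | 30.0 | 87.5 | 0 |
| Wednesday's | 8.00 | 78.2 | 0.4 |
| Wednesday's | 15.0 | 82.2 | 1.8 |
| Wednesday's | 20.0 | 85.8 | 0.6 |
| Wednesday's | 30.0 | 87.3 | 0 |

(readings scatter by 1 percentage point)

- the Q standing at 2.0 d, as a percentage of the Z charged
- the change that raises the amount of Q at 2.0 d, in percent of the Z charged most ("none" if none brings more than 2 percentage points) (west / north-west / none)
- amount of Q at 2.0 d, in percent of the Z charged, after west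

- west: doubling the amount of X, all else as stated
- north-west: doubling the transfer coefficient of X, all else as stated

- in the second phase: X; everything else is in the first
- charges count per volume of the first phase; a concentration in a rate is the amount of a species over the volume of its own phase; every rate counts per litre of the first phase
- the numbers in the tables scatter with a standard deviation of 1 percentage point
- the earlier runs hold the two phases in the same ratio of volumes as the flask asked about

My first way follows one leftover molecule and supposes it is never lost, with the same chance of becoming Q each hour. The two leftovers give 0.0234 /h. I call this the drain, the share of the leftover turning into Q per hour, an apparent first-order rate constant. Carried to 2.0 d, it gives 91.7%.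

My second way ignores the leftover and watches the climb. Q rises 4.2 points from 8.00 h to 15.0 h and 1.5 points from 20.0 h to 30.0 h. A climb fading at that pace, 0.100 /h, reaches 88.2%.

The two ways part by 3.5 points, and each cheats somewhere. The drain reads 0.0317 /h early but 0.0116 /h late, lower, so part of the leftover looks lost and I take the first way to read high. The second way leans on a late rise that carries a scatter of 1 point, and that rise is less than twice the scatter. I expect something between them, about 90.0%. Both earlier runs hold X at 2.5 equiv, so this reckoning is silent on the changes.

The forecast says 88.5%, chooses west with 92%, and holds that “doubling X helps most”. The flask gives 91.4%, and west is best: it gains 3.4 points to reach 94.8%, against 1.7 points for the other change.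

    J ⇌ X, rate k1*([J] - [X]/K1) per volume of the first phase (partition coefficient = 1.90, kL = 1.20 /h)
    Z + J → Q (k = 43.0 /M/h)
    2 Z → D (k = 0.680 /M/h)
    Z ⇌ L (K = 2.20, k = 0.120 /h)
    J + E → G (k = 0.950 /M/h)

On this flask the figure reckoned with the drain stood 0.30 points above the result. The neighbouring flask is the same one read at 12 h. Starting from the leftover at 8.00 h and running the drain up to that time leaves 19.2%, so I reckon Q at 80.8%. That flask holds 81.3% of Q, with D at 6.24% and L at 11.6%.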